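**Direct plan (sketch)**

A direct plan would make both nitrogen rings first and the macrocycle last: hydrogenation of the pyridinol ester A1 would give the all-cis piperidinol ester A2 as a racemate.
After resolution, two differently protected copies of A2 would be joined by esterification and macrolactonisation to the N-Cbz/N-Boc dilactone A3.
Hydrogenolysis would give the amine A4, which would be N-chlorinated and dehydrochlorinated to the ring A imine before the Boc group is removed.
Weak point 1, the hydrogenation of A1 with later kinetic resolution: the three ring stereocentres would be set only as a racemate, and half of the material would be discarded.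
Weak point 2, the unsymmetrical joining of two copies of A2: about six protection, deprotection and activation steps would build no bond of the skeleton.
Weak point 3, the dehydrochlorination of the N-chloro derivative of A4: it would have to choose C2–H over C6–H late in the route, and the epimerisable 3-acyloxy imine would then have to survive an acid deprotection.

**Retrosynthetic overview of the new route**

- Feature used: in ring A and in ring B the ester oxygen sits on C3, next to C2, which carries the methyl group and the nitrogen. O–C3–C2(–CH3) is therefore the oxidised form of a branched allylic ester O–CH–CH=CH2, and N–C2 is the condensation product of the C6 amine with a C2 methyl ketone.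
- Key disconnections: both O–C3 bonds (alkyl–oxygen, not acyl–oxygen) are cut to a carboxylic acid plus a terminal alkyne by rhodium-catalysed hydro-acyloxylation, intermolecular for ring A and as the macrocyclisation for ring B. Both N–C2 bonds are cut last.
- Ring order: the 26-membered dilactone first (step 10), then ring B by hydrogenolysis and reductive amination (step 12), then ring A by acid-triggered condensation that stops at the imine (step 13).
- Stereocentres: C6 of both rings from one sulfinamide-directed Grignard addition, C3 of both rings by catalyst control, C2 of ring B by substrate-controlled hydrogenation. Nothing is resolved.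
- Weak points avoided by design: no free hydroxyl ever exists, so nothing is O-protected or activated. The imine is never made by dehydrogenation, because the oxidation level of each ring is fixed by its nitrogen protecting group (Cbz for ring B, Boc for ring A).

Key step: step 10

Remark (assumption): the (R,R) enantiomer of Cp-DIOP, the cyclopentylidene ketal analogue of DIOP, is assumed to give the (S)-configured branched allylic ester; if a model coupling showed the opposite sense, the (S,S) ligand would be used in steps 7 and 10.

**Route**

Step 1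
Reactants: 1 methyl 9-oxononanoate; 2 (R)-2-methylpropane-2-sulfinamide
Product: 3 methyl (E)-9-{[(R)-tert-butylsulfinyl]imino}nonanoate
Conditions: CuSO4 (anhydrous), CH2Cl2, rt
Reagents that add atoms: none
Why: Dehydrative condensation of an aldehyde with tert-butanesulfinamide (N-sulfinyl imine formation) leaves the methyl ester alone and gives the (E)-aldimine that carries the chiral director for C6 of both rings.

Step 2
Reactants: 3 methyl (E)-9-{[(R)-tert-butylsulfinyl]imino}nonanoate; 4 (5-chloropent-1-yn-1-yl)trimethylsilane
Product: 6 methyl (9R)-9-{[(R)-tert-butylsulfinyl]amino}-14-(trimethylsilyl)tetradec-13-ynoate, via Grignard reagent 5 (not isolated)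
Conditions: 4, Mg, THF, 50 °C; then 3, CH2Cl2, −78 to −40 °C; aq NH4Cl
Reagents that add atoms: none
Why: Grignard addition to the N-sulfinyl aldimine through a six-membered chair transition state (magnesium bound to the sulfinyl oxygen, tert-butyl group equatorial) should place the alkyl group on the face that gives (9R), the later C6 of ring A and ring B; the aldimine reacts much faster than the methyl ester at low temperature, and a minor diastereomer would be removed by chromatography.

Step 3
Reactants: 6 methyl (9R)-9-{[(R)-tert-butylsulfinyl]amino}-14-(trimethylsilyl)tetradec-13-ynoate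
Product: 7 methyl (9R)-9-amino-14-(trimethylsilyl)tetradec-13-ynoate hydrochloride
Conditions: HCl (4 M in dioxane), MeOH, 0 °C; evaporate, triturate with Et2O/hexane
Reagents that add atoms: hydrogen chloride, Cl
Why: Acid methanolysis of the sulfinamide N–S bond (cleavage of the sulfinyl auxiliary) touches neither the stereocentre, the alkynylsilane nor the methyl ester, and the amine is isolated once as its stable hydrochloride, which then serves both branches of the route.

Step 4
Reactants: 7 methyl (9R)-9-amino-14-(trimethylsilyl)tetradec-13-ynoate hydrochloride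
Product: 9 methyl (9R)-9-[(tert-butoxycarbonyl)amino]tetradec-13-ynoate, via desilylated free amine 8 (not isolated)
Conditions: K2CO3, MeOH, rt; then Boc2O, rt
Reagents that add atoms: di-tert-butyl dicarbonate, CC(C)(C)OC(=O)OC(=O)OC(C)(C)C
Why: Carbonate in methanol frees the amine and protodesilylates the alkynylsilane (the methyl ester can only exchange with itself), and N-acylation with Boc2O in the same flask touches no stereocentre; the Boc group marks this unit as ring A, whose nitrogen is released last.

Step 5
Reactants: 7 methyl (9R)-9-amino-14-(trimethylsilyl)tetradec-13-ynoate hydrochloride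
Product: 10 methyl (9R)-9-{[(benzyloxy)carbonyl]amino}-14-(trimethylsilyl)tetradec-13-ynoate
Conditions: CbzCl, NaHCO3, EtOAc/H2O, 0 °C to rt
Reagents that add atoms: benzyl chloroformate, O=C(Cl)OCc1ccccc1
Why: Schotten–Baumann carbamoylation under bicarbonate keeps the alkynylsilane, which masks this alkyne during step 7; the Cbz group marks this unit as ring B, whose nitrogen is released under hydrogen.

Step 6
Reactants: 10 methyl (9R)-9-{[(benzyloxy)carbonyl]amino}-14-(trimethylsilyl)tetradec-13-ynoate
Product: 11 (9R)-9-{[(benzyloxy)carbonyl]amino}-14-(trimethylsilyl)tetradec-13-ynoic acid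
Conditions: Me3SnOH, ClCH2CH2Cl, 70 °C; 0.5 M HCl wash
Reagents that add atoms: trimethyltin hydroxide, C[Sn](C)(C)O
Why: Trimethyltin hydroxide hydrolysis of a methyl ester delivers hydroxide to the carbonyl group from tin and should be neither basic nor nucleophilic enough to attack the alkynylsilane or the carbamate.

Step 7
Reactants: 11 (9R)-9-{[(benzyloxy)carbonyl]amino}-14-(trimethylsilyl)tetradec-13-ynoic acid; 9 methyl (9R)-9-[(tert-butoxycarbonyl)amino]tetradec-13-ynoate
Product: 13 (3S,6R)-6-[(tert-butoxycarbonyl)amino]-14-methoxy-14-oxotetradec-1-en-3-yl (9R)-9-{[(benzyloxy)carbonyl]amino}-14-(trimethylsilyl)tetradec-13-ynoate, via allene isomer 12 (not isolated)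
Conditions: [Rh(cod)Cl]2 (cat.), (R,R)-Cp-DIOP (cat.), 9 (1.3 equiv), ClCH2CH2Cl, 40 °C
Reagents that add atoms: none
Why: Rhodium-catalysed redox-neutral addition of a carboxylic acid to a terminal alkyne (alkyne-to-allene isomerisation by a rhodium hydride, then C–O reductive elimination from the π-allyl rhodium carboxylate at the substituted terminus) gives the branched allylic ester and sets C3 of ring A (S) under control of the chiral diphosphine; the silyl-capped alkyne of 11 cannot isomerise to a terminal allene and stays out.

Step 8
Reactants: 13 (3S,6R)-6-[(tert-butoxycarbonyl)amino]-14-methoxy-14-oxotetradec-1-en-3-yl (9R)-9-{[(benzyloxy)carbonyl]amino}-14-(trimethylsilyl)tetradec-13-ynoate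
Product: 14 (3S,6R)-6-[(tert-butoxycarbonyl)amino]-14-methoxy-14-oxotetradec-1-en-3-yl (9R)-9-{[(benzyloxy)carbonyl]amino}tetradec-13-ynoate
Conditions: TBAF, AcOH, THF, 0 °C
Reagents that add atoms: none
Why: Fluoride-mediated protodesilylation of the alkynylsilane, buffered by acetic acid, frees the second alkyne without touching the esters or the carbamates.

Step 9
Reactants: 14 (3S,6R)-6-[(tert-butoxycarbonyl)amino]-14-methoxy-14-oxotetradec-1-en-3-yl (9R)-9-{[(benzyloxy)carbonyl]amino}tetradec-13-ynoate
Product: 15 (9R,12S)-12-{[(9R)-9-{[(benzyloxy)carbonyl]amino}tetradec-13-ynoyl]oxy}-9-[(tert-butoxycarbonyl)amino]tetradec-13-enoic acid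
Conditions: Me3SnOH, ClCH2CH2Cl, 70 °C; cold 0.5 M HCl wash
Reagents that add atoms: trimethyltin hydroxide, C[Sn](C)(C)O
Why: Trimethyltin hydroxide hydrolysis favours the unhindered methyl ester over the internal ester of the branched secondary allylic alcohol, and the brief cold acid wash should not harm the Boc group.

Step 10
Reactants: 15 (9R,12S)-12-{[(9R)-9-{[(benzyloxy)carbonyl]amino}tetradec-13-ynoyl]oxy}-9-[(tert-butoxycarbonyl)amino]tetradec-13-enoic acid
Product: 17 divinyl dilactone tert-butyl N-[(10R,13S,23R,26S)-23-{[(benzyloxy)carbonyl]amino}-13,26-diethenyl-2,15-dioxo-1,14-dioxacyclohexacosan-10-yl]carbamate, via allenyl seco acid 16 (not isolated)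
Conditions: [Rh(cod)Cl]2 (cat.), (R,R)-Cp-DIOP (cat.), ClCH2CH2Cl, 60 °C, high dilution, slow addition of 15
Reagents that add atoms: none
Why: This is the redox-neutral rhodium-catalysed addition of a carboxylic acid to a terminal alkyne run intramolecularly: the acid O–H adds oxidatively to monovalent rhodium, the rhodium hydride isomerises the unit B alkyne to the terminal allene 16, hydrometalation gives a π-allyl rhodium carboxylate, and C–O reductive elimination at the substituted allyl terminus forms the O–C3 bond of ring B as a branched allylic ester. The closest known reaction types are the rhodium/diphosphine macrolactonisation of ω-alkynyl carboxylic acids to vinyl-substituted macrolactones and the enantioselective head-to-tail cyclodimerisation of ω-allenyl carboxylic acids to macrodiolides. The 26-membered ring closes end to end by bonding of the unit A carboxylate oxygen to C12 of unit B, an unstrained large-ring closure that only has to beat oligomerisation, which high dilution and slow addition should secure. The new stereocentre (C3 of ring B, S) is set by the chiral diphosphine on rhodium in the reductive elimination, and the existing centres lie at least three atoms away and should not override the catalyst. The step needs branched over linear regioselectivity, which is inherent to this catalyst system, and O- over N-allylation, which should hold because only the carboxylate is bound to rhodium while the carbamate N–H groups are not acidic enough to add. The precursor 15 holds no hydroxyl group and no activated ester, so nothing has to be protected or activated for the ring closure.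

Step 11
Reactants: 17 divinyl dilactone
Product: 18 diacetyl dilactone tert-butyl N-[(10R,13S,23R,26S)-13,26-diacetyl-23-{[(benzyloxy)carbonyl]amino}-2,15-dioxo-1,14-dioxacyclohexacosan-10-yl]carbamate
Conditions: PdCl2(quinox) (cat.; quinox = 2-(4,5-dihydrooxazol-2-yl)quinoline), AgSbF6 (cat.), aq TBHP (70%), CH2Cl2, 0 °C to rt
Reagents that add atoms: tert-butyl hydroperoxide, CC(C)(C)OO
Why: The peroxide-mediated Wacker-type oxidation with the cationic quinoline–oxazoline complex of divalent palladium turns protected allylic alcohols, allylic esters included, into methyl ketones under catalyst control without loss of configuration at the allylic carbon, so both vinyl groups become the C2 acetyl groups of ring A and ring B under base-free conditions that suit the two α-acyloxy ketones.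

Step 12
Reactants: 18 diacetyl dilactone
Product: 21 ring B-closed dilactone (ring B as all-cis (2S,3S,6R)-2-methylpiperidine; unit A unchanged as NHBoc ketone), via amino ketone 19 (not isolated), via cyclic imine 20 (not isolated)
Conditions: H2 (1 atm), Pd/C, EtOAc/EtOH, rt
Reagents that add atoms: none
Why: Hydrogenolysis of the benzyl carbamate frees the C6 amine of ring B, which condenses with its own C2 ketone in a six-membered ring closure, and the imine is hydrogenated from the face opposite the pseudoaxial C3 acyloxy group, the face that also carries the C6 hydrogen, so the C2 methyl should end up cis to both substituents (2S); the Boc-protected nitrogen of unit A cannot condense, so its ketone waits.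

Step 13
Reactants: 21 ring B-closed dilactone
Product: 23 CNP0304114.1 (target), via ammonium ketone salt 22 (not isolated)
Conditions: TFA/CH2Cl2 (1:4), 0 °C; cold aq NaHCO3
Reagents that add atoms: none
Why: Acidolysis of the Boc group frees the C6 amine of ring A, which on neutralisation condenses with the C2 methyl ketone (intramolecular imine formation), so the C2=N bond can only form at the carbon that carries the methyl group; no reducing agent is present, ring B is only protonated, and the short cold treatment should keep C3 of ring A from epimerising through the enamine.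

**Compound list**

1 | methyl 9-oxononanoate | O=CCCCCCCCC(=O)OC | starting material
2 | (R)-2-methylpropane-2-sulfinamide | CC(C)(C)[S@@](=O)N | starting material
3 | methyl (E)-9-{[(R)-tert-butylsulfinyl]imino}nonanoate | CC(C)(C)[S@@](=O)/N=C/CCCCCCCC(=O)OC | intermediate
4 | (5-chloropent-1-yn-1-yl)trimethylsilane | C[Si](C)(C)C#CCCCCl | starting material
5 | [5-(trimethylsilyl)pent-4-yn-1-yl]magnesium chloride | C[Si](C)(C)C#CCCC[Mg]Cl | intermediate
6 | methyl (9R)-9-{[(R)-tert-butylsulfinyl]amino}-14-(trimethylsilyl)tetradec-13-ynoate | CC(C)(C)[S@@](=O)N[C@@H](CCCC#C[Si](C)(C)C)CCCCCCCC(=O)OC | intermediate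
7 | methyl (9R)-9-amino-14-(trimethylsilyl)tetradec-13-ynoate hydrochloride | Cl.N[C@@H](CCCC#C[Si](C)(C)C)CCCCCCCC(=O)OC | intermediate
8 | methyl (9R)-9-aminotetradec-13-ynoate | N[C@@H](CCCC#C)CCCCCCCC(=O)OC | intermediate
9 | methyl (9R)-9-[(tert-butoxycarbonyl)amino]tetradec-13-ynoate | CC(C)(C)OC(=O)N[C@@H](CCCC#C)CCCCCCCC(=O)OC | intermediate
10 | methyl (9R)-9-{[(benzyloxy)carbonyl]amino}-14-(trimethylsilyl)tetradec-13-ynoate | O=C(OCc1ccccc1)N[C@@H](CCCC#C[Si](C)(C)C)CCCCCCCC(=O)OC | intermediate
11 | (9R)-9-{[(benzyloxy)carbonyl]amino}-14-(trimethylsilyl)tetradec-13-ynoic acid | O=C(OCc1ccccc1)N[C@@H](CCCC#C[Si](C)(C)C)CCCCCCCC(=O)O | intermediate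
12 | methyl (9R)-9-[(tert-butoxycarbonyl)amino]tetradeca-12,13-dienoate | C=C=CCC[C@H](NC(=O)OC(C)(C)C)CCCCCCCC(=O)OC | intermediate
13 | (3S,6R)-6-[(tert-butoxycarbonyl)amino]-14-methoxy-14-oxotetradec-1-en-3-yl (9R)-9-{[(benzyloxy)carbonyl]amino}-14-(trimethylsilyl)tetradec-13-ynoate | C=C[C@H](CC[C@H](NC(=O)OC(C)(C)C)CCCCCCCC(=O)OC)OC(=O)CCCCCCC[C@@H](NC(=O)OCc1ccccc1)CCCC#C[Si](C)(C)C | intermediate
14 | (3S,6R)-6-[(tert-butoxycarbonyl)amino]-14-methoxy-14-oxotetradec-1-en-3-yl (9R)-9-{[(benzyloxy)carbonyl]amino}tetradec-13-ynoate | C=C[C@H](CC[C@H](NC(=O)OC(C)(C)C)CCCCCCCC(=O)OC)OC(=O)CCCCCCC[C@@H](NC(=O)OCc1ccccc1)CCCC#C | intermediate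
15 | (9R,12S)-12-{[(9R)-9-{[(benzyloxy)carbonyl]amino}tetradec-13-ynoyl]oxy}-9-[(tert-butoxycarbonyl)amino]tetradec-13-enoic acid | C=C[C@H](CC[C@H](NC(=O)OC(C)(C)C)CCCCCCCC(=O)O)OC(=O)CCCCCCC[C@@H](NC(=O)OCc1ccccc1)CCCC#C | intermediate
16 | (9R,12S)-12-{[(9R)-9-{[(benzyloxy)carbonyl]amino}tetradeca-12,13-dienoyl]oxy}-9-[(tert-butoxycarbonyl)amino]tetradec-13-enoic acid | C=C[C@H](CC[C@H](NC(=O)OC(C)(C)C)CCCCCCCC(=O)O)OC(=O)CCCCCCC[C@@H](NC(=O)OCc1ccccc1)CCC=C=C | intermediate
17 | tert-butyl N-[(10R,13S,23R,26S)-23-{[(benzyloxy)carbonyl]amino}-13,26-diethenyl-2,15-dioxo-1,14-dioxacyclohexacosan-10-yl]carbamate (26-membered divinyl dilactone) | C=C[C@@H]1CC[C@H](NC(=O)OC(C)(C)C)CCCCCCCC(=O)O[C@H](C=C)CC[C@H](NC(=O)OCc2ccccc2)CCCCCCCC(=O)O1 | intermediate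
18 | tert-butyl N-[(10R,13S,23R,26S)-13,26-diacetyl-23-{[(benzyloxy)carbonyl]amino}-2,15-dioxo-1,14-dioxacyclohexacosan-10-yl]carbamate (diacetyl dilactone) | CC(=O)[C@@H]1CC[C@H](NC(=O)OC(C)(C)C)CCCCCCCC(=O)O[C@H](C(C)=O)CC[C@H](NC(=O)OCc2ccccc2)CCCCCCCC(=O)O1 | intermediate
19 | tert-butyl N-[(10R,13S,23R,26S)-13,26-diacetyl-23-amino-2,15-dioxo-1,14-dioxacyclohexacosan-10-yl]carbamate | CC(=O)[C@@H]1CC[C@H](NC(=O)OC(C)(C)C)CCCCCCCC(=O)O[C@H](C(C)=O)CC[C@H](N)CCCCCCCC(=O)O1 | intermediate
20 | dilactone with ring B closed as the (3S,6R)-2-methyl-3,4,5,6-tetrahydropyridine (C2=N); unit A open as (9R)-NHBoc and (12S)-acetyl carbinol ester | CC(=O)[C@@H]1CC[C@H](NC(=O)OC(C)(C)C)CCCCCCCC(=O)O[C@H]2CC[C@@H](CCCCCCCC(=O)O1)N=C2C | intermediate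
21 | dilactone with ring B as the all-cis (2S,3S,6R)-2-methylpiperidine; unit A open as (9R)-NHBoc and (12S)-acetyl carbinol ester | CC(=O)[C@@H]1CC[C@H](NC(=O)OC(C)(C)C)CCCCCCCC(=O)O[C@H]2CC[C@@H](CCCCCCCC(=O)O1)N[C@H]2C | intermediate
22 | bis(trifluoroacetate) of 21 without the Boc group (unit A as (9R)-ammonium and (12S)-acetyl carbinol ester) | CC(=O)[C@@H]1CC[C@H](N)CCCCCCCC(=O)O[C@H]2CC[C@@H](CCCCCCCC(=O)O1)N[C@H]2C.OC(=O)C(F)(F)F.OC(=O)C(F)(F)F | intermediate
23 | CNP0304114.1: dilactone with ring A as the (3S,6R)-2-methyl imine and ring B as the all-cis (2S,3S,6R)-piperidine | CC1=N[C@@H]2CCCCCCCC(=O)O[C@H]3CC[C@@H](CCCCCCCC(=O)O[C@H]1CC2)N[C@H]3C | target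

**Step count and risks**

Total step count: 13. Longest linear sequence: 12 (steps 1, 2, 3, 5, 6, 7, 8, 9, 10, 11, 12, 13).

Most likely to fail, first: step 10. The ring closure could lose to oligomerisation, the reductive elimination could turn to the linear allylic ester, the catalyst could give the wrong configuration at C3 of ring B, or a carbamate nitrogen could capture the allyl intermediate. The fallback would make the O–C3 bond of ring B intermolecularly and close the ring at the acyl carbon instead. It sets out from 14: the same rhodium catalyst would add chloroacetic acid (excess) to the alkyne to give the chloroacetate F1. Thiourea and NaHCO3 in ethanol would remove the chloroacetyl group to give the hydroxy ester F2. Me3SnOH would then give the seco hydroxy acid F3. A Shiina macrolactonisation (MNBA, DMAP, CH2Cl2, high dilution, rt) would close the ring to 17, where the route is rejoined.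

Second: step 7. With an aliphatic acid and an aliphatic alkyne the catalyst might give insufficient facial selectivity at C3 of ring A, or the valuable acid 11 might be consumed by slow engagement of its silyl-capped alkyne. The fallback would set the carbinol with a cheap aromatic acid and form the ester by classical acylation. It sets out from 9: rhodium-catalysed addition of benzoic acid (excess) would give the benzoate F4. K2CO3 in methanol, in which the methyl ester is degenerate, would release the allylic alcohol F5, whose configuration could be checked and upgraded by chromatography. A Steglich esterification of F5 with acid 11 (EDC·HCl, DMAP, CH2Cl2, 0 °C) would give 13, where the route is rejoined.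

Third: step 11. The oxidation could add oxygen at the terminal carbon to give aldehydes, a carbamate nitrogen could attack the palladium-bound alkene, or the allylic ester could ionise and lose its configuration. The fallback would replace the palladium oxidation by a radical hydration and a separate oxidation. It sets out from 17: a Mukaiyama hydration (Co(acac)2 cat., PhSiH3, O2, THF, rt) would add water in the Markovnikov sense through the secondary radical to give the bis(1-hydroxyethyl) dilactone F6 as a mixture of carbinol epimers. Dess–Martin periodinane (CH2Cl2, NaHCO3, rt) would oxidise both carbinols to give 18, where the route is rejoined.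

**Further compounds**

F1 | step 10 | chloroacetate: 14 in which the unit B alkyne terminus has become the (S)-configured CH(OCOCH2Cl)–CH=CH2 group | C=C[C@H](CC[C@H](NC(=O)OC(C)(C)C)CCCCCCCC(=O)OC)OC(=O)CCCCCCC[C@@H](NC(=O)OCc1ccccc1)CC[C@@H](C=C)OC(=O)CCl
F2 | step 10 | hydroxy ester: F1 without the chloroacetyl group (free (S)-allylic alcohol in unit B, methyl ester in unit A) | C=C[C@H](CC[C@H](NC(=O)OC(C)(C)C)CCCCCCCC(=O)OC)OC(=O)CCCCCCC[C@@H](NC(=O)OCc1ccccc1)CC[C@@H](C=C)O
F3 | step 10 | seco hydroxy acid: F2 with the methyl ester cleaved | C=C[C@H](CC[C@H](NC(=O)OC(C)(C)C)CCCCCCCC(=O)O)OC(=O)CCCCCCC[C@@H](NC(=O)OCc1ccccc1)CC[C@@H](C=C)O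
F4 | step 7 | methyl (9R,12S)-12-(benzoyloxy)-9-[(tert-butoxycarbonyl)amino]tetradec-13-enoate | C=C[C@H](CC[C@H](NC(=O)OC(C)(C)C)CCCCCCCC(=O)OC)OC(=O)c1ccccc1
F5 | step 7 | methyl (9R,12S)-9-[(tert-butoxycarbonyl)amino]-12-hydroxytetradec-13-enoate | C=C[C@H](CC[C@H](NC(=O)OC(C)(C)C)CCCCCCCC(=O)OC)O
F6 | step 11 | bis(1-hydroxyethyl) dilactone: 17 with both vinyl groups hydrated to CH(OH)CH3 (carbinol epimers) | CC(O)[C@@H]1CC[C@H](NC(=O)OC(C)(C)C)CCCCCCCC(=O)O[C@H](C(C)O)CC[C@H](NC(=O)OCc2ccccc2)CCCCCCCC(=O)O1
A1 | direct plan | methyl 8-(5-hydroxy-6-methylpyridin-2-yl)octanoate | Cc1nc(CCCCCCCC(=O)OC)ccc1O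
A2 | direct plan | rac-methyl 8-[(2R*,5S*,6S*)-5-hydroxy-6-methylpiperidin-2-yl]octanoate (all-cis racemate) | O[C@H]1CC[C@@H](CCCCCCCC(=O)OC)N[C@H]1C.O[C@@H]1CC[C@H](CCCCCCCC(=O)OC)N[C@@H]1C
A3 | direct plan | 26-membered dilactone with both rings as all-cis (2S,3S,6R)-piperidines, ring A N-Cbz, ring B N-Boc | C[C@@H]1N(C(=O)OCc4ccccc4)[C@@H]2CCCCCCCC(=O)O[C@H]3CC[C@@H](CCCCCCCC(=O)O[C@H]1CC2)N(C(=O)OC(C)(C)C)[C@H]3C
A4 | direct plan | the same dilactone with ring A N–H and ring B N-Boc | C[C@@H]1N[C@@H]2CCCCCCCC(=O)O[C@H]3CC[C@@H](CCCCCCCC(=O)O[C@H]1CC2)N(C(=O)OC(C)(C)C)[C@H]3C
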